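**Plan**
- Retrosynthetic cuts, in order: the C7 acetate; the ring bond C14–C1 and the diene bond C2–C3; the chain bonds C13–C14 and C5–C6; last the oxolane bonds O–C11 and C12–OH.
- Enabling feature: the cis-oxolane (O, C8, C9, C10, C11) has oxygen on both exocyclic neighbours, C7 and C12. O7/O8 form a 1,2-diol that can hold osmium and deliver O8 plus a second oxygen to a Z C11=C12 alkene.
- Forward order: geraniol gives the C6–C13 chain; the oxolane closes first (step 8); C3–C5 arrive by epoxide opening, C14 by epoxide methylenation, C1/C2 by Negishi coupling; the 14-membered ring closes last at C14–C1 by B-alkyl Suzuki coupling, then acetylation.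
- Stereochemistry: C7 from one Sharpless epoxidation; C8 from inverting hydration of that epoxide; C11 and C12 relayed in step 8; 3E from syn carboalumination; C1=C2 geometry from cis bromoboration.

Key step: step 8

Remark: atoms are numbered around the 14-membered carbocycle of the target (C1 isopropyl, C4 vinylic methyl, C7 acetate, C8/C11 ether bridge, C12 tertiary hydroxyl); the target is 7R,8S,11R,12S with 1E,3E diene.

Step 1
Reactants: 1 geraniol
Product: 2 [(2R,3R)-3-methyl-3-(4-methylpent-3-en-1-yl)oxiran-2-yl]methanol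
Conditions: Ti(OiPr)4 (5 mol%), diethyl D-(−)-tartrate (6 mol%), t-BuOOH, 4 Å molecular sieves, CH2Cl2, −20 °C
Reagents that add atoms: tert-butyl hydroperoxide, CC(C)(C)OO
Why: Katsuki–Sharpless asymmetric epoxidation of the allylic alcohol only; the D-tartrate complex gives the (2R,3R)-epoxide (C7 and C8), the enantiomer of the familiar L-tartrate product, and the remote alkene is not touched.

Step 2
Reactants: 2 [(2R,3R)-3-methyl-3-(4-methylpent-3-en-1-yl)oxiran-2-yl]methanol
Product: 3 (2S,3R)-2-(chloromethyl)-3-methyl-3-(4-methylpent-3-en-1-yl)oxirane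
Conditions: PPh3, CCl4, NaHCO3, reflux
Reagents that add atoms: tetrachloromethane, ClC(Cl)(Cl)Cl
Why: Appel chlorination of the primary alcohol under buffered neutral conditions that spare epoxide and alkene; the chloride caps C6 through step 8 and later serves as leaving group for the C6–C7 epoxide (descriptor at C7 changes by priority only).

Step 3
Reactants: 3 (2S,3R)-2-(chloromethyl)-3-methyl-3-(4-methylpent-3-en-1-yl)oxirane
Product: 5 3-[(2R,3S)-3-(chloromethyl)-2-methyloxiran-2-yl]propanal, via ozonide 4 (not isolated)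
Conditions: O3, CH2Cl2, −78 °C; then PPh3, −78 °C → rt
Reagents that add atoms: ozone, [O-][O+]=O
Why: Ozonolysis with reductive work-up cleaves the only alkene to the C11 aldehyde; epoxide and alkyl chloride are inert to ozone.

Step 4
Reactants: 5 3-[(2R,3S)-3-(chloromethyl)-2-methyloxiran-2-yl]propanal; 6 methyl 2-[bis(2,2,2-trifluoroethoxy)phosphoryl]propanoate
Product: 7 methyl (2Z)-5-[(2R,3S)-3-(chloromethyl)-2-methyloxiran-2-yl]-2-methylpent-2-enoate
Conditions: 6, KN(SiMe3)2, 18-crown-6, THF, −78 °C; then 5, −78 °C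
Reagents that add atoms: none
Why: Still–Gennari olefination; the trifluoroethyl phosphonate with a crown-separated potassium ion eliminates fast from the kinetic adduct and should give the Z trisubstituted C11=C12 enoate.

Step 5
Reactants: 7 methyl (2Z)-5-[(2R,3S)-3-(chloromethyl)-2-methyloxiran-2-yl]-2-methylpent-2-enoate
Product: 8 methyl (2Z,6S,7S)-8-chloro-6,7-dihydroxy-2,6-dimethyloct-2-enoate
Conditions: HClO4 (cat.), THF/H2O, 0 °C → rt
Reagents that add atoms: water, O
Why: Acid-catalysed epoxide hydration in which water attacks the tertiary C8 anti to the protonated oxygen, inverting C8 and leaving the C7–O bond untouched (anti diol of the original E alkene); the chloromethyl group disfavours attack at C7 and the electron-poor enoate cannot participate.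

Step 6
Reactants: 8 methyl (2Z,6S,7S)-8-chloro-6,7-dihydroxy-2,6-dimethyloct-2-enoate
Product: 9 (2Z,6S,7S)-8-chloro-2,6-dimethyloct-2-ene-1,6,7-triol
Conditions: i-Bu2AlH (5 equiv), CH2Cl2, −78 → −20 °C; aq. potassium sodium tartrate
Reagents that add atoms: none
Why: 1,2-Reduction of the enoate to the Z allylic alcohol by i-Bu2AlH; excess reagent covers the two free hydroxyls, and the aluminium alkoxide at C7 is too weak a nucleophile to displace chloride at low temperature.

Step 7
Reactants: 9 (2Z,6S,7S)-8-chloro-2,6-dimethyloct-2-ene-1,6,7-triol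
Product: 10 (2S,3S,6Z)-8-{[tert-butyl(diphenyl)silyl]oxy}-1-chloro-3,7-dimethyloct-6-ene-2,3-diol
Conditions: t-BuPh2SiCl (1.05 equiv), imidazole, CH2Cl2, 0 °C
Reagents that add atoms: tert-butyl(chloro)diphenylsilane, CC(C)(C)[Si](Cl)(c1ccccc1)c1ccccc1
Why: Sterically controlled silylation of the primary allylic hydroxyl; the hindered secondary and tertiary hydroxyls stay free as the osmium-binding diol.

Step 8
Reactants: 10 (2S,3S,6Z)-8-{[tert-butyl(diphenyl)silyl]oxy}-1-chloro-3,7-dimethyloct-6-ene-2,3-diol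
Product: 11 (2S)-1-{[tert-butyl(diphenyl)silyl]oxy}-2-{(2R,5S)-5-[(1S)-2-chloro-1-hydroxyethyl]-5-methyloxolan-2-yl}propan-2-ol
Conditions: K2OsO2(OH)4 (5 mol%), pyridine N-oxide (3 equiv), citric acid (0.75 equiv), Cu(OTf)2 (0.5 equiv), MeCN/aq. Na2HPO4–NaH2PO4 buffer (pH 6.5), 60 °C
Reagents that add atoms: pyridine N-oxide, [O-][n+]1ccccc1
Why: The 7,8-diol condenses with hexavalent osmium to a glycolate, and an Os=O bond together with the Os–O8 bond adds across the tethered C11=C12 alkene in an intramolecular [3+2] step; pyridine N-oxide then returns tetravalent osmium to the hexavalent state and acid releases the product, which is the known osmium-catalysed oxidative cyclisation of 5,6-dihydroxyalkenes to cis-oxolanes. The oxolane closes 5-exo by O8–C11 bond formation. C11 and C12 are set by syn delivery of O8 and the oxo oxygen to one face of the Z alkene, and that face is dictated by the existing C8 centre because the metal is chelated by O7 and O8, which places the C7 and C12 arms cis on the ring (11R,12S). The step needs only the internal diol to bind the metal and only a five-membered ring to form: C6 carries chlorine and C13 a silyl ether, so no other diol is available, and O7 could close only a six-membered ring from a strained chelate. Pyridine N-oxide does not raise osmium to the octavalent state, so ordinary dihydroxylation of the alkene should not compete.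

Step 9
Reactants: 11 (2S)-1-{[tert-butyl(diphenyl)silyl]oxy}-2-{(2R,5S)-5-[(1S)-2-chloro-1-hydroxyethyl]-5-methyloxolan-2-yl}propan-2-ol
Product: 12 (2S)-1-{[tert-butyl(diphenyl)silyl]oxy}-2-{(2R,5S)-5-methyl-5-[(2R)-oxiran-2-yl]oxolan-2-yl}propan-2-ol
Conditions: K2CO3, MeOH, 0 °C → rt
Reagents that add atoms: none
Why: Intramolecular Williamson closure of the chlorohydrin; the C7 alkoxide displaces chloride at C6, so C7 keeps its configuration, and the silyl ether and tertiary alcohol are stable to carbonate.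

Step 10
Reactants: 12 (2S)-1-{[tert-butyl(diphenyl)silyl]oxy}-2-{(2R,5S)-5-methyl-5-[(2R)-oxiran-2-yl]oxolan-2-yl}propan-2-ol; 13 1-(trimethylsilyl)prop-1-yne
Product: 14 (1R)-1-[(2S,5R)-5-{(2S)-1-{[tert-butyl(diphenyl)silyl]oxy}-2-hydroxypropan-2-yl}-2-methyloxolan-2-yl]-5-(trimethylsilyl)pent-4-yn-1-ol
Conditions: 13 (4 equiv), n-BuLi (3.8 equiv), THF, −78 → −20 °C; then 12, BF3·OEt2 (2 equiv), −78 °C
Reagents that add atoms: none
Why: BF3-assisted SN2 opening of the terminal epoxide at the unsubstituted C6 by the propargylic lithium reagent forms C5–C6; the silyl group directs reaction to the propargylic carbon, and the tertiary hydroxyl rides through as its lithium alkoxide.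

Step 11
Reactants: 14 (1R)-1-[(2S,5R)-5-{(2S)-1-{[tert-butyl(diphenyl)silyl]oxy}-2-hydroxypropan-2-yl}-2-methyloxolan-2-yl]-5-(trimethylsilyl)pent-4-yn-1-ol
Product: 15 (2S)-2-{(2R,5S)-5-[(1R)-1-hydroxypent-4-yn-1-yl]-5-methyloxolan-2-yl}propane-1,2-diol
Conditions: Bu4NF (3 equiv), THF, 0 °C → rt
Reagents that add atoms: none
Why: Fluoride-induced desilylation removes the silyl ether at C13 and the alkynyl silane at C3 in one operation.

Step 12
Reactants: 15 (2S)-2-{(2R,5S)-5-[(1R)-1-hydroxypent-4-yn-1-yl]-5-methyloxolan-2-yl}propane-1,2-diol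
Product: 17 (1R)-1-{(2S,5R)-2-methyl-5-[(2S)-2-methyloxiran-2-yl]oxolan-2-yl}pent-4-yn-1-ol, via primary tosylate 16 (not isolated)
Conditions: TsCl (1.05 equiv), Et3N, Bu2SnO (2 mol%), CH2Cl2, 0 °C → rt; then K2CO3, MeOH, rt
Reagents that add atoms: none
Why: Tin-catalysed sulfonylation selects the primary hydroxyl of the 1,2-diol over the hindered secondary C7 hydroxyl, and base then closes the C12–C13 epoxide by Williamson displacement, with C12 keeping its configuration because its C–O bond is not broken.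

Step 13
Reactants: 17 (1R)-1-{(2S,5R)-2-methyl-5-[(2S)-2-methyloxiran-2-yl]oxolan-2-yl}pent-4-yn-1-ol
Product: 18 (1R)-1-{(2S,5R)-5-[(2S)-2-hydroxybut-3-en-2-yl]-2-methyloxolan-2-yl}pent-4-yn-1-ol
Conditions: Me3S+ I− (6 equiv), n-BuLi (5.8 equiv), THF, −10 °C; then 17, −10 °C → rt
Reagents that add atoms: trimethylsulfonium iodide, C[S+](C)C.[I-]
Why: One-carbon homologation of an epoxide to an allylic alcohol with excess dimethylsulfonium methylide (the Corey–Chaykovsky ylide); the ylide opens the epoxide at C13, a second equivalent eliminates dimethyl sulfide, and the result is the C13=C14 vinyl group, with the alkyne and hydroxyl simply deprotonated.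

Step 14
Reactants: 19 3-methylbut-1-yne
Product: 22 (1Z)-2-bromo-1-iodo-3-methylbut-1-ene, via alkenyldibromoborane 20 (not isolated), via alkenylboronic acid 21 (not isolated)
Conditions: BBr3, CH2Cl2, −78 °C → rt; ice–water; then NaOAc, ICl, MeOH, 0 °C
Reagents that add atoms: boron tribromide, BrB(Br)Br; iodine monochloride, ClI
Why: Bromoboration adds B and Br syn across the terminal alkyne with bromine on the internal carbon, and iododeboronation with ICl/NaOAc proceeds with retention, so bromine (future C14 site on C1) and iodine (future C3 site on C2) end cis.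

Step 15
Reactants: 18 (1R)-1-{(2S,5R)-5-[(2S)-2-hydroxybut-3-en-2-yl]-2-methyloxolan-2-yl}pent-4-yn-1-ol; 22 (1Z)-2-bromo-1-iodo-3-methylbut-1-ene
Product: 24 (1R,4E,6Z)-7-bromo-1-{(2S,5R)-5-[(2S)-2-hydroxybut-3-en-2-yl]-2-methyloxolan-2-yl}-4,8-dimethylnona-4,6-dien-1-ol, via alkenylalane 23 (not isolated)
Conditions: Me3Al (6 equiv), Cp2ZrCl2 (1 equiv), CH2Cl2, −25 °C → rt; volatiles removed; then 22 (1.5 equiv), Pd(PPh3)4 (5 mol%), ZnCl2 (co-catalyst), THF, rt
Reagents that add atoms: trimethylaluminium, C[Al](C)C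
Why: Negishi zirconium-catalysed carboalumination adds methyl and aluminium syn to the terminal alkyne (aluminium on C3), and the palladium-catalysed Negishi coupling then joins C3 to C2 with retention on both partners, oxidative addition choosing the C–I bond over the hindered C–Br bond; this fixes 3E and leaves bromine cis to C3 on C1.

Step 16
Reactants: 24 (1R,4E,6Z)-7-bromo-1-{(2S,5R)-5-[(2S)-2-hydroxybut-3-en-2-yl]-2-methyloxolan-2-yl}-4,8-dimethylnona-4,6-dien-1-ol
Product: 26 (1S,2R,5E,7E,11S,12R)-1,5,11-trimethyl-8-(propan-2-yl)-15-oxabicyclo[10.2.1]pentadeca-5,7-diene-2,11-diol, via alkylborane 25 (not isolated)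
Conditions: 9-BBN dimer (3 equiv), THF, rt; aq. Cs2CO3; then slow addition to Pd(dppf)Cl2 (20 mol%), AsPh3 (40 mol%), Cs2CO3, DMF/THF/H2O, 50 °C, about 1 mM
Reagents that add atoms: none
Why: 9-BBN hydroborates only the monosubstituted C13=C14 alkene with boron at C14, and the intramolecular B-alkyl Suzuki–Miyaura coupling with the dienyl bromide closes the 14-membered ring at C14–C1 with retention of alkene geometry; free hydroxyls are tolerated and high dilution favours ring closure.

Step 17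
Reactants: 26 (1S,2R,5E,7E,11S,12R)-1,5,11-trimethyl-8-(propan-2-yl)-15-oxabicyclo[10.2.1]pentadeca-5,7-diene-2,11-diol
Product: 27 (1S,2R,5E,7E,11S,12R)-11-hydroxy-1,5,11-trimethyl-8-(propan-2-yl)-15-oxabicyclo[10.2.1]pentadeca-5,7-dien-2-yl acetate
Conditions: Ac2O, pyridine, DMAP (cat.), CH2Cl2, 0 °C → rt
Reagents that add atoms: acetic anhydride, CC(=O)OC(C)=O
Why: Nucleophile-catalysed acylation esterifies the secondary C7 hydroxyl, while the tertiary C12 hydroxyl does not react under these mild conditions.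

**Compound list**
1 | geraniol, (2E)-3,7-dimethylocta-2,6-dien-1-ol | CC(C)=CCC/C(C)=C/CO | starting material
2 | [(2R,3R)-3-methyl-3-(4-methylpent-3-en-1-yl)oxiran-2-yl]methanol | CC(C)=CCC[C@@]1(C)O[C@@H]1CO | intermediate
3 | (2S,3R)-2-(chloromethyl)-3-methyl-3-(4-methylpent-3-en-1-yl)oxirane | CC(C)=CCC[C@@]1(C)O[C@@H]1CCl | intermediate
4 | 3-{2-[(2R,3S)-3-(chloromethyl)-2-methyloxiran-2-yl]ethyl}-5,5-dimethyl-1,2,4-trioxolane (ozonide, not isolated) | CC1(C)OOC(CC[C@@]2(C)O[C@@H]2CCl)O1 | intermediate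
5 | 3-[(2R,3S)-3-(chloromethyl)-2-methyloxiran-2-yl]propanal | O=CCC[C@@]1(C)O[C@@H]1CCl | intermediate
6 | methyl 2-[bis(2,2,2-trifluoroethoxy)phosphoryl]propanoate | COC(=O)C(C)P(=O)(OCC(F)(F)F)OCC(F)(F)F | starting material
7 | methyl (2Z)-5-[(2R,3S)-3-(chloromethyl)-2-methyloxiran-2-yl]-2-methylpent-2-enoate | COC(=O)/C(C)=C\CC[C@@]1(C)O[C@@H]1CCl | intermediate
8 | methyl (2Z,6S,7S)-8-chloro-6,7-dihydroxy-2,6-dimethyloct-2-enoate | COC(=O)/C(C)=C\CC[C@](C)(O)[C@H](O)CCl | intermediate
9 | (2Z,6S,7S)-8-chloro-2,6-dimethyloct-2-ene-1,6,7-triol | OC/C(C)=C\CC[C@](C)(O)[C@H](O)CCl | intermediate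
10 | (2S,3S,6Z)-8-{[tert-butyl(diphenyl)silyl]oxy}-1-chloro-3,7-dimethyloct-6-ene-2,3-diol | ClC[C@@H](O)[C@@](C)(O)CC/C=C(C)\CO[Si](c1ccccc1)(c1ccccc1)C(C)(C)C | intermediate
11 | (2S)-1-{[tert-butyl(diphenyl)silyl]oxy}-2-{(2R,5S)-5-[(1S)-2-chloro-1-hydroxyethyl]-5-methyloxolan-2-yl}propan-2-ol | ClC[C@@H](O)[C@]1(C)CC[C@@H](O1)[C@@](C)(O)CO[Si](c1ccccc1)(c1ccccc1)C(C)(C)C | intermediate
12 | (2S)-1-{[tert-butyl(diphenyl)silyl]oxy}-2-{(2R,5S)-5-methyl-5-[(2R)-oxiran-2-yl]oxolan-2-yl}propan-2-ol | C1O[C@H]1[C@]2(C)CC[C@@H](O2)[C@@](C)(O)CO[Si](c3ccccc3)(c3ccccc3)C(C)(C)C | intermediate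
13 | 1-(trimethylsilyl)prop-1-yne | CC#C[Si](C)(C)C | starting material
14 | (1R)-1-[(2S,5R)-5-{(2S)-1-{[tert-butyl(diphenyl)silyl]oxy}-2-hydroxypropan-2-yl}-2-methyloxolan-2-yl]-5-(trimethylsilyl)pent-4-yn-1-ol | C[Si](C)(C)C#CCC[C@@H](O)[C@]1(C)CC[C@@H](O1)[C@@](C)(O)CO[Si](c1ccccc1)(c1ccccc1)C(C)(C)C | intermediate
15 | (2S)-2-{(2R,5S)-5-[(1R)-1-hydroxypent-4-yn-1-yl]-5-methyloxolan-2-yl}propane-1,2-diol | C#CCC[C@@H](O)[C@]1(C)CC[C@@H](O1)[C@@](C)(O)CO | intermediate
16 | (2S)-2-hydroxy-2-{(2R,5S)-5-[(1R)-1-hydroxypent-4-yn-1-yl]-5-methyloxolan-2-yl}propyl 4-methylbenzenesulfonate (not isolated) | C#CCC[C@@H](O)[C@]1(C)CC[C@@H](O1)[C@@](C)(O)COS(=O)(=O)c1ccc(C)cc1 | intermediate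
17 | (1R)-1-{(2S,5R)-2-methyl-5-[(2S)-2-methyloxiran-2-yl]oxolan-2-yl}pent-4-yn-1-ol | C#CCC[C@@H](O)[C@]1(C)CC[C@@H](O1)[C@@]2(C)OC2 | intermediate
18 | (1R)-1-{(2S,5R)-5-[(2S)-2-hydroxybut-3-en-2-yl]-2-methyloxolan-2-yl}pent-4-yn-1-ol | C#CCC[C@@H](O)[C@]1(C)CC[C@@H](O1)[C@@](C)(O)C=C | intermediate
19 | 3-methylbut-1-yne | CC(C)C#C | starting material
20 | dibromo[(1Z)-2-bromo-3-methylbut-1-en-1-yl]borane (not isolated) | CC(C)/C(Br)=C/B(Br)Br | intermediate
21 | [(1Z)-2-bromo-3-methylbut-1-en-1-yl]boronic acid (not isolated) | CC(C)/C(Br)=C/B(O)O | intermediate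
22 | (1Z)-2-bromo-1-iodo-3-methylbut-1-ene | CC(C)/C(Br)=C/I | intermediate
23 | E-alkenyl(dimethyl)alane from 18, aluminium on C3, both hydroxyls as dimethylaluminium alkoxides (not isolated) | C[Al](C)/C=C(C)/CC[C@@H](O[Al](C)C)[C@]1(C)CC[C@@H](O1)[C@@](C)(O[Al](C)C)C=C | intermediate
24 | (1R,4E,6Z)-7-bromo-1-{(2S,5R)-5-[(2S)-2-hydroxybut-3-en-2-yl]-2-methyloxolan-2-yl}-4,8-dimethylnona-4,6-dien-1-ol | CC(C)/C(Br)=C/C=C(C)/CC[C@@H](O)[C@]1(C)CC[C@@H](O1)[C@@](C)(O)C=C | intermediate
25 | C14 B-alkyl-9-borabicyclo[3.3.1]nonane adduct of 24 (not isolated) | CC(C)/C(Br)=C/C=C(C)/CC[C@@H](O)[C@]1(C)CC[C@@H](O1)[C@@](C)(O)CCB1C2CCCC1CCC2 | intermediate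
26 | (1S,2R,5E,7E,11S,12R)-1,5,11-trimethyl-8-(propan-2-yl)-15-oxabicyclo[10.2.1]pentadeca-5,7-diene-2,11-diol | O[C@@H]1CC/C(C)=C/C=C(/C(C)C)CC[C@](C)(O)[C@H]2CC[C@]1(C)O2 | intermediate
27 | (1S,2R,5E,7E,11S,12R)-11-hydroxy-1,5,11-trimethyl-8-(propan-2-yl)-15-oxabicyclo[10.2.1]pentadeca-5,7-dien-2-yl acetate | CC(=O)O[C@@H]1CC/C(C)=C/C=C(/C(C)C)CC[C@](C)(O)[C@H]2CC[C@]1(C)O2 | target

**Step count**
Total steps: 17 (16 in the main line plus one for fragment 22).
Longest linear sequence: 16 steps from geraniol (steps 1–13 and 15–17).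

**Steps most likely to fail**

Step 8. Addition of the hindered tertiary osmate oxygen to a trisubstituted alkene may be slower than hydrolysis of the glycolate or acid-promoted ionisation of the tertiary carbinol, giving poor conversion. The fallback replaces syn oxidative cyclisation of the Z alkene by anti epoxidation–cyclisation of the E alkene; it sets out from 5 and returns at 11.
- Wittig olefination of 5 with methyl 2-(triphenylphosphoranylidene)propanoate (CH2Cl2, rt) should give the E epoxy chloride enoate F1.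
- Hydration as in step 5 gives the E chloro diol ester F2, i-Bu2AlH reduction the E allylic alcohol triol F3, and silylation the E isomer of 10 F4.
- Shi epoxidation with the L-fructose-derived ketone (KHSO5 as 2KHSO5·KHSO4·K2SO4, K2CO3 buffer, MeCN/dimethoxymethane/H2O, 0 °C) should give the (11S,12S)-epoxide F5.
- A trace of camphorsulfonic acid in CH2Cl2 then closes the oxolane by 5-exo attack of the C8 hydroxyl on C11 with inversion. Anti addition across the E alkene gives the same relative configuration as syn addition across the Z alkene, so the product is 11.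

Step 16. Oligomerisation and protodeboronation may outrun the slow oxidative addition and transmetalation at the alpha-branched dienyl bromide during ring closure. The fallback stages the closure through an isolated, protected alkyl iodide and an alkylzinc; it sets out from 24 and returns at 26.
- Et3SiOTf/2,6-lutidine gives the bis(triethylsilyl) ether F6.
- 9-BBN, then NaOH/H2O2, gives the primary C14 alcohol F7; I2/PPh3/imidazole gives the primary iodide F8.
- Zinc insertion (Zn dust, LiCl, THF) gives the alkylzinc iodide F9, which is added slowly to Pd(OAc)2/SPhos in THF/NMP so that an intramolecular Negishi coupling forms C14–C1 and gives the bis-silylated macrocycle F10.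
- Bu4NF returns 26.

Step 15. Protonolysis of the alkenylalane by aluminium alkoxides, or competing methyl transfer and loss of halide selectivity at the dihalide, may erode the one-pot coupling. The fallback separates the two events and reverses the polarity of the isopropyl fragment; it sets out from 18 and returns at 24.
- 18 is carboaluminated as before but quenched with I2 (THF, −30 °C) to give the E alkenyl iodide F11, which is purified.
- 19 is bromoborated to 20 as in step 14 and esterified with pinacol to the Z bromoalkenyl pinacol boronate F12.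
- Suzuki–Miyaura coupling of F11 with F12 (Pd(dppf)Cl2, aq. K3PO4, THF, rt) joins C2 to C3, the iodide reacting ahead of the hindered bromide, to give 24.

**Further compounds**
F1 | step 8 | methyl (2E)-5-[(2R,3S)-3-(chloromethyl)-2-methyloxiran-2-yl]-2-methylpent-2-enoate | COC(=O)/C(C)=C/CC[C@@]1(C)O[C@@H]1CCl
F2 | step 8 | methyl (2E,6S,7S)-8-chloro-6,7-dihydroxy-2,6-dimethyloct-2-enoate | COC(=O)/C(C)=C/CC[C@](C)(O)[C@H](O)CCl
F3 | step 8 | (2E,6S,7S)-8-chloro-2,6-dimethyloct-2-ene-1,6,7-triol | OC/C(C)=C/CC[C@](C)(O)[C@H](O)CCl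
F4 | step 8 | (2S,3S,6E)-8-{[tert-butyl(diphenyl)silyl]oxy}-1-chloro-3,7-dimethyloct-6-ene-2,3-diol | ClC[C@@H](O)[C@@](C)(O)CC/C=C(C)/CO[Si](c1ccccc1)(c1ccccc1)C(C)(C)C
F5 | step 8 | (2S,3S)-5-[(2S,3S)-3-({[tert-butyl(diphenyl)silyl]oxy}methyl)-3-methyloxiran-2-yl]-1-chloro-3-methylpentane-2,3-diol | ClC[C@@H](O)[C@@](C)(O)CC[C@@H]1O[C@@]1(C)CO[Si](c2ccccc2)(c2ccccc2)C(C)(C)C
F6 | step 16 | bis(triethylsilyl) ether of 24 (O7 and O12 silylated) | CC(C)/C(Br)=C/C=C(C)/CC[C@@H](O[Si](CC)(CC)CC)[C@]1(C)CC[C@@H](O1)[C@@](C)(O[Si](CC)(CC)CC)C=C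
F7 | step 16 | primary C14 alcohol from hydroboration–oxidation of F6 | CC(C)/C(Br)=C/C=C(C)/CC[C@@H](O[Si](CC)(CC)CC)[C@]1(C)CC[C@@H](O1)[C@@](C)(O[Si](CC)(CC)CC)CCO
F8 | step 16 | primary C14 iodide from F7 | CC(C)/C(Br)=C/C=C(C)/CC[C@@H](O[Si](CC)(CC)CC)[C@]1(C)CC[C@@H](O1)[C@@](C)(O[Si](CC)(CC)CC)CCI
F9 | step 16 | C14 alkylzinc iodide from F8 | CC(C)/C(Br)=C/C=C(C)/CC[C@@H](O[Si](CC)(CC)CC)[C@]1(C)CC[C@@H](O1)[C@@](C)(O[Si](CC)(CC)CC)CC[Zn]I
F10 | step 16 | bis(triethylsilyl) ether of 26 | CC[Si](CC)(CC)O[C@@H]1CC/C(C)=C/C=C(/C(C)C)CC[C@](C)(O[Si](CC)(CC)CC)[C@H]2CC[C@]1(C)O2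
F11 | step 15 | (1R,4E)-1-{(2S,5R)-5-[(2S)-2-hydroxybut-3-en-2-yl]-2-methyloxolan-2-yl}-5-iodo-4-methylpent-4-en-1-ol | I/C=C(C)/CC[C@@H](O)[C@]1(C)CC[C@@H](O1)[C@@](C)(O)C=C
F12 | step 15 | 2-[(1Z)-2-bromo-3-methylbut-1-en-1-yl]-4,4,5,5-tetramethyl-1,3,2-dioxaborolane | CC(C)/C(Br)=C/B1OC(C)(C)C(C)(C)O1
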